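**Target:** (3S)-3-(5-hydroxy-2,2-dimethyl-2H-chromen-6-yl)-8-(3-methylbut-2-en-1-yl)-3,4-dihydro-2H-chromen-7-ol (C25H28O4). The single stereocentre C3 is (S) by CIP analysis of the given SMILES.

## Retrosynthetic overview

1. The C3 stereocentre is set last, by asymmetric transfer hydrogenation of the achiral 2'-hydroxyisoflav-3-ene 17 (new step).
2. Ring C of 17 comes from the 3-arylcoumarin 15 (lactone reduced to the 2H-pyran); 15 comes from Knoevenagel condensation and translactonisation of salicylaldehyde 8 with aryl lactone 13.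
3. The aryl–C3 bond is made by a 1,2-aryl shift: aldehyde 6 plus ethyl diazoacetate gives the formyl ester 10 (closed as hemiacetal 11), which is deformylated and lactonised to 13.
4. Both aryl units come from 2,4-dihydroxybenzaldehyde 3 (from resorcinol): prenal builds the dimethylpyran of ring B, prenyl bromide gives the C8 side chain of ring A.
5. Ring order: pyran on ring B (step 2), temporary furanone (steps 4–5), ring C as coumarin (step 6), ring C as 2H-pyran (step 7), stereocentre (step 8).

**Assumption:** the absolute sense of induction in step 8 cannot be predicted from precedent. (R)-TRIP is written; if it favours the (3R)-product, (S)-TRIP is used with everything else unchanged.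

## Route

**Step 1**
Reactants: 1 resorcinol
Product: 3 2,4-dihydroxybenzaldehyde, via iminium chloride 2 (not isolated)
Conditions: POCl3, DMF, MeCN, −15 to 25 °C; then H2O, 50 °C
Reagents that add atoms: N,N-dimethylformamide, CN(C)C=O; water, O
Why: Vilsmeier–Haack formylation attacks the most electron-rich position of resorcinol (para to one OH, ortho to the other) and stops at the monoaldehyde.

**Step 2**
Reactants: 3 2,4-dihydroxybenzaldehyde; 4 3-methylbut-2-enal
Product: 6 5-hydroxy-2,2-dimethyl-2H-chromene-6-carbaldehyde, via quinone methide dienone 5 (not isolated)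
Conditions: pyridine, 120 °C (sealed tube)
Reagents that add atoms: none
Why: Base-mediated chromenylation: the 2-OH is locked in a hydrogen bond to the formyl group, so the free 4-OH directs Knoevenagel-type C-alkylation to C3, and the dienone closes by oxa-6π electrocyclisation to the angular chromene.

**Step 3**
Reactants: 3 2,4-dihydroxybenzaldehyde; 7 1-bromo-3-methylbut-2-ene
Product: 8 2,4-dihydroxy-3-(3-methylbut-2-en-1-yl)benzaldehyde
Conditions: KOH, H2O, 0 °C to rt
Reagents that add atoms: none
Why: Nuclear C-prenylation of the ambident phenoxide in water places the prenyl group at C3 between the two oxygens; the reaction is known for this substrate but the yield is modest (O- and C5-alkylation compete).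

**Step 4**
Reactants: 6 5-hydroxy-2,2-dimethyl-2H-chromene-6-carbaldehyde; 9 ethyl diazoacetate
Product: 11 ethyl 2-hydroxy-7,7-dimethyl-2,3-dihydro-7H-furo[2,3-f]chromene-3-carboxylate (diastereomer mixture), via formyl ester 10 (not isolated)
Conditions: HBF4·OEt2 (10 mol%), CH2Cl2, −78 °C to rt
Reagents that add atoms: none
Why: Brønsted acid-catalysed aldehyde–diazoacetate homologation (Büchner–Curtius–Schlotterbeck type): after the diazoacetate adds to the protonated aldehyde, the electron-rich 2,4-dioxygenated aryl group shifts 1,2 from the carbinol carbon to the diazonium carbon with loss of N2 (aryl migrates in preference to hydride), and the ortho-OH traps the new formyl group as the hemiacetal; this is the skeletal step that creates the aryl–C3 bond.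

**Step 5**
Reactants: 11 ethyl 2-hydroxy-7,7-dimethyl-2,3-dihydro-7H-furo[2,3-f]chromene-3-carboxylate
Product: 13 7,7-dimethyl-3,7-dihydro-2H-furo[2,3-f]chromen-2-one, via arylacetic acid 12 (not isolated)
Conditions: 2 M NaOH, EtOH–H2O, 60 °C, Ar; then 2 M HCl; then N-(3-dimethylaminopropyl)-N'-ethylcarbodiimide hydrochloride (EDC·HCl), CH2Cl2, rt
Reagents that add atoms: sodium hydroxide, [Na+].[OH-]
Why: Hydroxide removes the formyl group by retro-Claisen cleavage (as formate) and saponifies the ester, and carbodiimide dehydration of the 2-hydroxyarylacetic acid closes the five-membered aryl lactone.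

**Step 6**
Reactants: 13 7,7-dimethyl-3,7-dihydro-2H-furo[2,3-f]chromen-2-one; 8 2,4-dihydroxy-3-(3-methylbut-2-en-1-yl)benzaldehyde
Product: 15 7-hydroxy-3-(5-hydroxy-2,2-dimethyl-2H-chromen-6-yl)-8-(3-methylbut-2-en-1-yl)-2H-chromen-2-one, via arylidene lactone 14 (not isolated)
Conditions: Et3N (1.5 equiv), EtOH, 78 °C, Ar
Reagents that add atoms: none
Why: Knoevenagel condensation of the acidic lactone CH2 with the salicylaldehyde, then translactonisation (the ring A ortho-OH opens the five-membered lactone and closes the more stable coumarin), gives the 3-(2-hydroxyaryl)coumarin without protecting groups.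

**Step 7**
Reactants: 15 7-hydroxy-3-(5-hydroxy-2,2-dimethyl-2H-chromen-6-yl)-8-(3-methylbut-2-en-1-yl)-2H-chromen-2-one
Product: 17 3-(5-hydroxy-2,2-dimethyl-2H-chromen-6-yl)-8-(3-methylbut-2-en-1-yl)-2H-chromen-7-ol, via allylic diol 16 (not isolated)
Conditions: i-Bu2AlH (6 equiv), THF, −78 to 0 °C; aq. KNaC4H4O6 work-up; then pyridinium p-toluenesulfonate (10 mol%), toluene, 40 °C
Reagents that add atoms: none
Why: i-Bu2AlH reduces the unsaturated lactone by 1,2-addition to the (Z)-allylic diol and leaves the isolated alkenes alone, and mild acid ionises the allylic alcohol to a vinyl ortho-quinone methide that closes (oxa-6π) to the 2H-chromene.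

**Step 8**
Reactants: 17 3-(5-hydroxy-2,2-dimethyl-2H-chromen-6-yl)-8-(3-methylbut-2-en-1-yl)-2H-chromen-7-ol
Product: 19 (3S)-3-(5-hydroxy-2,2-dimethyl-2H-chromen-6-yl)-8-(3-methylbut-2-en-1-yl)-3,4-dihydro-2H-chromen-7-ol, via ortho-quinone methide 18 (not isolated)
Conditions: (R)-3,3'-bis(2,4,6-triisopropylphenyl)-1,1'-binaphthalene-2,2'-diyl hydrogen phosphate ((R)-TRIP, 10 mol%), diethyl 2,6-dimethyl-1,4-dihydropyridine-3,5-dicarboxylate (Hantzsch ester, 1.3 equiv), toluene, 0 °C, Ar, dark
Reagents that add atoms: none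
Why: Proposed new method: chiral phosphoric acid-catalysed asymmetric transfer hydrogenation of a 2'-hydroxyisoflav-3-ene, in which the catalyst relays the 2'-OH proton to C4 to give the ring B ortho-quinone methide 18 hydrogen-bonded to the phosphate, the Hantzsch ester N–H binds the phosphoryl oxygen, and hydride is delivered to one face of the prochiral C3, setting the (3S) centre and re-aromatising ring B; the weak acid does not protonate the prenyl group, and the ring B pyran alkene could only give a less stabilised secondary quinone methide; closest known reaction type: phosphoric acid/Hantzsch ester transfer hydrogenation of ortho-hydroxy-1,1-diarylethenes through ortho-quinone methides.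

## Compound list

1 | resorcinol (benzene-1,3-diol) | Oc1cccc(O)c1 | starting material
2 | (2,4-dihydroxybenzylidene)dimethyliminium chloride | C[N+](C)=Cc1ccc(O)cc1O.[Cl-] | intermediate
3 | 2,4-dihydroxybenzaldehyde | O=Cc1ccc(O)cc1O | intermediate
4 | 3-methylbut-2-enal | CC(C)=CC=O | starting material
5 | 2-hydroxy-3-(3-methylbut-2-en-1-ylidene)-4-oxocyclohexa-1,5-diene-1-carbaldehyde | CC(C)=CC=C1C(=O)C=CC(C=O)=C1O | intermediate
6 | 5-hydroxy-2,2-dimethyl-2H-chromene-6-carbaldehyde | CC1(C)C=Cc2c(O1)ccc(C=O)c2O | intermediate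
7 | 1-bromo-3-methylbut-2-ene | CC(C)=CCBr | starting material
8 | 2,4-dihydroxy-3-(3-methylbut-2-en-1-yl)benzaldehyde | CC(C)=CCc1c(O)ccc(C=O)c1O | intermediate
9 | ethyl diazoacetate | CCOC(=O)C=[N+]=[N-] | starting material
10 | ethyl 2-(5-hydroxy-2,2-dimethyl-2H-chromen-6-yl)-3-oxopropanoate | CCOC(=O)C(C=O)c1ccc2OC(C)(C)C=Cc2c1O | intermediate
11 | ethyl 2-hydroxy-7,7-dimethyl-2,3-dihydro-7H-furo[2,3-f]chromene-3-carboxylate (cyclic hemiacetal of 10, diastereomer mixture) | CCOC(=O)C1C(O)Oc2c1ccc1OC(C)(C)C=Cc21 | intermediate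
12 | 2-(5-hydroxy-2,2-dimethyl-2H-chromen-6-yl)acetic acid | OC(=O)Cc1ccc2OC(C)(C)C=Cc2c1O | intermediate
13 | 7,7-dimethyl-3,7-dihydro-2H-furo[2,3-f]chromen-2-one | O=C1Cc2ccc3OC(C)(C)C=Cc3c2O1 | intermediate
14 | 3-[(2,4-dihydroxy-3-(3-methylbut-2-en-1-yl)phenyl)methylidene]-7,7-dimethyl-3,7-dihydro-2H-furo[2,3-f]chromen-2-one (E/Z mixture) | CC(C)=CCc1c(O)ccc(C=C2C(=O)Oc3c2ccc2OC(C)(C)C=Cc32)c1O | intermediate
15 | 7-hydroxy-3-(5-hydroxy-2,2-dimethyl-2H-chromen-6-yl)-8-(3-methylbut-2-en-1-yl)-2H-chromen-2-one | CC(C)=CCc1c(O)ccc2C=C(c3ccc4OC(C)(C)C=Cc4c3O)C(=O)Oc12 | intermediate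
16 | 4-[(1Z)-3-hydroxy-2-(5-hydroxy-2,2-dimethyl-2H-chromen-6-yl)prop-1-en-1-yl]-2-(3-methylbut-2-en-1-yl)benzene-1,3-diol | CC(C)=CCc1c(O)ccc(/C=C(\CO)c2ccc3OC(C)(C)C=Cc3c2O)c1O | intermediate
17 | 3-(5-hydroxy-2,2-dimethyl-2H-chromen-6-yl)-8-(3-methylbut-2-en-1-yl)-2H-chromen-7-ol | CC(C)=CCc1c(O)ccc2C=C(c3ccc4OC(C)(C)C=Cc4c3O)COc12 | intermediate
18 | 6-[7-hydroxy-8-(3-methylbut-2-en-1-yl)-2H-chromen-3(4H)-ylidene]-2,2-dimethyl-2H-chromen-5(6H)-one (ring B ortho-quinone methide) | CC(C)=CCc1c(O)ccc2CC(=C3C=CC4=C(C=CC(C)(C)O4)C3=O)COc12 | intermediate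
19 | (3S)-3-(5-hydroxy-2,2-dimethyl-2H-chromen-6-yl)-8-(3-methylbut-2-en-1-yl)-3,4-dihydro-2H-chromen-7-ol | CC(C)=CCc1c(O)ccc2c1OC[C@H](c1ccc3c(c1O)C=CC(C)(C)O3)C2 | target

## Step count and risks

Total steps: 8. Longest linear sequence: 7 (steps 1, 2, 4, 5, 6, 7, 8 from resorcinol).

**Step 8 (new method).** Risks: erosion of ee if C3 is protonated instead (ring A para-quinone methide path), reduction of the ring B pyran alkene, and acid-induced dimerisation of 17. The fallback uses known chemistry, sets out from 17 and returns at 19. Ionic hydrogenation of 17 with Et3SiH and CF3CO2H in CH2Cl2 at −20 °C gives racemic 3-(5-hydroxy-2,2-dimethyl-2H-chromen-6-yl)-8-(3-methylbut-2-en-1-yl)-3,4-dihydro-2H-chromen-7-ol F1. Preparative chiral supercritical-fluid chromatography on an amylose tris(3,5-dimethylphenylcarbamate) phase then gives 19 and the (3R)-enantiomer F2, which is discarded.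

**Step 3 (C-prenylation).** Risks: low yield and separation from the O-prenyl and C5-prenyl isomers. The fallback builds the same aldehyde by directed ortho-metalation; it sets out from 1 and returns at 8. Resorcinol 1 with MOMCl and i-Pr2NEt in CH2Cl2 gives 1,3-bis(methoxymethoxy)benzene F3. Lithiation between the two directing groups (n-BuLi, THF, 0 °C), then CuI (10 mol%) and bromide 7, gives 1,3-bis(methoxymethoxy)-2-(3-methylbut-2-en-1-yl)benzene F4. A second lithiation (n-BuLi, TMEDA, THF, −20 °C) quenched with DMF gives 2,4-bis(methoxymethoxy)-3-(3-methylbut-2-en-1-yl)benzaldehyde F5. HCl in MeOH at 50 °C removes both MOM groups to give 8.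

**Step 6 (condensation and translactonisation).** Risks: the aldehyde is deactivated as its phenoxide, and lactone 13 autoxidises in base. The fallback is an anhydride-mediated Perkin–Oglialoro condensation; it sets out from acid 12 (intercepted before the carbodiimide treatment) and aldehyde 8 and returns at 15. Heating 12 and 8 in Ac2O with Et3N at 110 °C gives 7-acetoxy-3-(5-acetoxy-2,2-dimethyl-2H-chromen-6-yl)-8-(3-methylbut-2-en-1-yl)-2H-chromen-2-one F6. Methanolysis (K2CO3, MeOH, rt, then acidification) removes both acetates to give 15.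

## Further compounds

F1 | step 8 | racemic 3-(5-hydroxy-2,2-dimethyl-2H-chromen-6-yl)-8-(3-methylbut-2-en-1-yl)-3,4-dihydro-2H-chromen-7-ol | CC(C)=CCc1c(O)ccc2c1OCC(c1ccc3c(c1O)C=CC(C)(C)O3)C2
F2 | step 8 | (3R)-3-(5-hydroxy-2,2-dimethyl-2H-chromen-6-yl)-8-(3-methylbut-2-en-1-yl)-3,4-dihydro-2H-chromen-7-ol | CC(C)=CCc1c(O)ccc2c1OC[C@@H](c1ccc3c(c1O)C=CC(C)(C)O3)C2
F3 | step 3 | 1,3-bis(methoxymethoxy)benzene | COCOc1cccc(OCOC)c1
F4 | step 3 | 1,3-bis(methoxymethoxy)-2-(3-methylbut-2-en-1-yl)benzene | COCOc1cccc(OCOC)c1CC=C(C)C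
F5 | step 3 | 2,4-bis(methoxymethoxy)-3-(3-methylbut-2-en-1-yl)benzaldehyde | COCOc1ccc(C=O)c(OCOC)c1CC=C(C)C
F6 | step 6 | 7-acetoxy-3-(5-acetoxy-2,2-dimethyl-2H-chromen-6-yl)-8-(3-methylbut-2-en-1-yl)-2H-chromen-2-one | CC(=O)Oc1ccc2C=C(c3ccc4OC(C)(C)C=Cc4c3OC(C)=O)C(=O)Oc2c1CC=C(C)C
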